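The route rests on cutting the pyran ring of the 2,2-dimethyl-2H-chromene at C2–C3 and C4–C4a, which releases C3=C4 as a two-carbon unit. The key step exploits the fact that O1 ties the gem-dimethyl carbon C2, a latent tertiary oxocarbenium centre, to C8a of the phloroglucinol ring A, whose ortho carbon C4a is nucleophilic. The cationic 2-oxadiene C2=O1–C8a=C4a takes up ethyl vinyl ether, an acetylene equivalent, in a formal [4+2] annulation. Loss of ethanol leaves the chromene. The precursor is the symmetric 4-isopropenyl ether of phloroacetophenone, in which both ortho carbons are equivalent. Ketone alpha-arylation and aerobic oxidation later build the benzil.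

Key step: step 2

Remark: chromene numbering (O1, C2, C3, C4, C4a, C5, C6, C7, C8, C8a) is used for all bicyclic compounds. The target has no stereocentre, so none has to be set.

Step 1
Reactants: 1 1-(2,4,6-trihydroxyphenyl)ethanone (phloroacetophenone, dried); 2 4,4,5,5-tetramethyl-2-(prop-1-en-2-yl)-1,3,2-dioxaborolane (isopropenylboronic acid pinacol ester)
Product: 3 1-[2,6-dihydroxy-4-(prop-1-en-2-yloxy)phenyl]ethanone
Conditions: 2 (1.1 equiv), Cu(OAc)2 (2.0 equiv), Et3N (4.0 equiv), 4 Å MS, MeCN–CH2Cl2, 23 °C; non-acidic work-up, Et3N-deactivated silica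
Reagents that add atoms: none
Why: Chan–Lam-type oxidative O-alkenylation, in which the isopropenyl group passes from boron to a divalent copper phenoxide before C–O reductive elimination, and the para hydroxyl should react first because it is the most acidic one and the only one not flanked by or hydrogen-bonded to the acetyl group.

Step 2
Reactants: 3 1-[2,6-dihydroxy-4-(prop-1-en-2-yloxy)phenyl]ethanone; 4 ethyl vinyl ether (ethoxyethene)
Product: 7 1-(5,7-dihydroxy-2,2-dimethyl-2H-chromen-6-yl)ethanone, via alpha-chloro ether 5 (not isolated), via 4-ethoxychroman 6 (not isolated)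
Conditions: HCl (1.0 M in Et2O, 1.05 equiv), CH2Cl2, −78 °C; then 2,6-di-tert-butyl-4-methylpyridine (DTBMP, 1.2 equiv), ZnCl2 (1.0 M in Et2O, 0.3 equiv), 4 (1.3 equiv, slow addition), −78 to −20 °C; then camphorsulfonic acid (0.4 equiv), 23 °C
Reagents that add atoms: none
Why: Proposed new method: HCl converts the enol ether of 3 into the tertiary alpha-chloro ether 5, ZnCl2 ionises it to the aryloxycarbenium ion (the cationic 2-oxadiene C2=O1–C8a=C4a), the CH2 terminus of 4 attacks C2 (C2–C3 bond), the new ethoxycarbenium carbon C4 is trapped by the ortho carbon C4a (C4–C4a bond) to give 6, and acid then expels ethanol to leave the C3=C4 alkene of 7. The closest known reaction types are the oxa-Povarov reaction of aldehyde-derived aryloxycarbenium ions with alkenes, the Povarov reaction with vinyl ethers as acetylene equivalents and the HCl-adduct/ZnCl2 initiation of controlled vinyl ether addition, whereas an acetone-derived oxadiene combined with in situ elimination to a 2,2-dimethyl-2H-chromene goes beyond them. The pyran ring closes as a stepwise formal [4+2] annulation whose second bond is a 6-exo-trig Friedel–Crafts attack on the oxocarbenium carbon, helped by the Thorpe–Ingold effect of the gem-dimethyl group and by the two free hydroxyls that keep ring A nucleophilic despite the acetyl group. The only new stereocentre, C4 of 6, forms without control (racemic) and is erased by the elimination. The step needs chemoselectivity (cation only from 3, 4 only as nucleophile, a single insertion), which is secured by pre-forming 5, by the proton trap DTBMP and by slow addition of 4 so that intramolecular capture outruns chain growth. It needs no regiocontrol, because the two ortho carbons flanking the enol ether oxygen of 3 are equivalent by symmetry and O1–C2 is already in place, which excludes the 8-acetyl isomer.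

Step 3
Reactants: 7 1-(5,7-dihydroxy-2,2-dimethyl-2H-chromen-6-yl)ethanone
Product: 8 1-{5-hydroxy-2,2-dimethyl-7-[(triisopropylsilyl)oxy]-2H-chromen-6-yl}ethanone
Conditions: TIPSCl (1.05 equiv), imidazole (2.5 equiv), DMF, 0 °C
Reagents that add atoms: chlorotriisopropylsilane (TIPSCl), CC(C)[Si](Cl)(C(C)C)C(C)C
Why: Sterically controlled O-silylation, in which the bulky chlorosilane should take the C7 hydroxyl (next to C8–H) because the C5 hydroxyl is buttressed by C4–H and held in the stronger hydrogen bond to the acetyl oxygen.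

Step 4
Reactants: 8 1-{5-hydroxy-2,2-dimethyl-7-[(triisopropylsilyl)oxy]-2H-chromen-6-yl}ethanone
Product: 9 1-{5-methoxy-2,2-dimethyl-7-[(triisopropylsilyl)oxy]-2H-chromen-6-yl}ethanone
Conditions: MeI (5 equiv), K2CO3 (3 equiv), DMF, 23 °C
Reagents that add atoms: iodomethane (MeI), CI
Why: Williamson O-methylation of the remaining chelated phenol, with a carbonate base too weak to enolise the ketone and a hindered silyl ether that should survive it.

Step 5
Reactants: 10 4-bromophenol; 11 1-bromo-3-methylbut-2-ene (prenyl bromide)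
Product: 12 1-bromo-4-[(3-methylbut-2-en-1-yl)oxy]benzene
Conditions: K2CO3 (1.5 equiv), acetone, reflux
Reagents that add atoms: none
Why: Williamson ether synthesis by SN2 attack of the phenoxide on the primary allylic bromide.

Step 6
Reactants: 9 1-{5-methoxy-2,2-dimethyl-7-[(triisopropylsilyl)oxy]-2H-chromen-6-yl}ethanone; 12 1-bromo-4-[(3-methylbut-2-en-1-yl)oxy]benzene
Product: 13 1-{5-methoxy-2,2-dimethyl-7-[(triisopropylsilyl)oxy]-2H-chromen-6-yl}-2-{4-[(3-methylbut-2-en-1-yl)oxy]phenyl}ethanone
Conditions: Pd2(dba)3 (2 mol %), Xantphos (4.5 mol %), K3PO4 (2.5 equiv), toluene, 85 °C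
Reagents that add atoms: none
Why: Buchwald–Hartwig–Miura ketone alpha-arylation (oxidative addition of 12 to zerovalent palladium, exchange with the potassium enolate of 9, C–C reductive elimination), in which the mild phosphate base should spare the silyl ether and the fast reaction of the C–Br bond should outrun ionisation of the prenyl ether.

Step 7
Reactants: 13 1-{5-methoxy-2,2-dimethyl-7-[(triisopropylsilyl)oxy]-2H-chromen-6-yl}-2-{4-[(3-methylbut-2-en-1-yl)oxy]phenyl}ethanone
Product: 14 1-{5-methoxy-2,2-dimethyl-7-[(triisopropylsilyl)oxy]-2H-chromen-6-yl}-2-{4-[(3-methylbut-2-en-1-yl)oxy]phenyl}ethane-1,2-dione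
Conditions: DABCO (0.3 equiv), air (1 atm), DMF, 85 °C
Reagents that add atoms: dioxygen, O=O
Why: Amine-catalysed aerobic oxidation of a deoxybenzoin to a benzil, in which the doubly activated CH2 enolises, traps O2 as the alpha-hydroperoxide and loses water in a Kornblum–DeLaMare-type step, without a reagent that attacks the chromene or prenyl alkenes.

Step 8
Reactants: 14 1-{5-methoxy-2,2-dimethyl-7-[(triisopropylsilyl)oxy]-2H-chromen-6-yl}-2-{4-[(3-methylbut-2-en-1-yl)oxy]phenyl}ethane-1,2-dione
Product: 15 ficucaricone C, 1-(7-hydroxy-5-methoxy-2,2-dimethyl-2H-chromen-6-yl)-2-{4-[(3-methylbut-2-en-1-yl)oxy]phenyl}ethane-1,2-dione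
Conditions: TBAF (1.1 equiv), AcOH (1.1 equiv), THF, 0 °C
Reagents that add atoms: none
Why: Fluoride-induced desilylation of the aryl silyl ether, driven by the Si–F bond and buffered with acetic acid so that the 1,2-diketone, the prenyl ether and the chromene should stay untouched.

Compound list
1 | 1-(2,4,6-trihydroxyphenyl)ethanone (phloroacetophenone) | CC(=O)c1c(O)cc(O)cc1O | starting material
2 | 4,4,5,5-tetramethyl-2-(prop-1-en-2-yl)-1,3,2-dioxaborolane | CC(=C)B1OC(C)(C)C(C)(C)O1 | starting material
3 | 1-[2,6-dihydroxy-4-(prop-1-en-2-yloxy)phenyl]ethanone | CC(=O)c1c(O)cc(OC(C)=C)cc1O | intermediate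
4 | ethyl vinyl ether | C=COCC | starting material
5 | 1-[4-(2-chloropropan-2-yloxy)-2,6-dihydroxyphenyl]ethanone (not isolated) | CC(=O)c1c(O)cc(OC(C)(C)Cl)cc1O | intermediate
6 | 1-(4-ethoxy-5,7-dihydroxy-2,2-dimethylchroman-6-yl)ethanone (racemic, not isolated) | CCOC1CC(C)(C)Oc2cc(O)c(C(C)=O)c(O)c21 | intermediate
7 | 1-(5,7-dihydroxy-2,2-dimethyl-2H-chromen-6-yl)ethanone | CC(=O)c1c(O)cc2OC(C)(C)C=Cc2c1O | intermediate
8 | 1-{5-hydroxy-2,2-dimethyl-7-[(triisopropylsilyl)oxy]-2H-chromen-6-yl}ethanone | CC(=O)c1c(O[Si](C(C)C)(C(C)C)C(C)C)cc2OC(C)(C)C=Cc2c1O | intermediate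
9 | 1-{5-methoxy-2,2-dimethyl-7-[(triisopropylsilyl)oxy]-2H-chromen-6-yl}ethanone | CC(=O)c1c(O[Si](C(C)C)(C(C)C)C(C)C)cc2OC(C)(C)C=Cc2c1OC | intermediate
10 | 4-bromophenol | Oc1ccc(Br)cc1 | starting material
11 | 1-bromo-3-methylbut-2-ene (prenyl bromide) | CC(C)=CCBr | starting material
12 | 1-bromo-4-[(3-methylbut-2-en-1-yl)oxy]benzene | CC(C)=CCOc1ccc(Br)cc1 | intermediate
13 | 1-{5-methoxy-2,2-dimethyl-7-[(triisopropylsilyl)oxy]-2H-chromen-6-yl}-2-{4-[(3-methylbut-2-en-1-yl)oxy]phenyl}ethanone | COc1c2C=CC(C)(C)Oc2cc(O[Si](C(C)C)(C(C)C)C(C)C)c1C(=O)Cc1ccc(OCC=C(C)C)cc1 | intermediate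
14 | 1-{5-methoxy-2,2-dimethyl-7-[(triisopropylsilyl)oxy]-2H-chromen-6-yl}-2-{4-[(3-methylbut-2-en-1-yl)oxy]phenyl}ethane-1,2-dione | COc1c2C=CC(C)(C)Oc2cc(O[Si](C(C)C)(C(C)C)C(C)C)c1C(=O)C(=O)c1ccc(OCC=C(C)C)cc1 | intermediate
15 | ficucaricone C | COc1c2c(cc(O)c1C(=O)C(=O)c1ccc(OCC=C(C)C)cc1)OC(C)(C)C=C2 | target

Total step count: 8. Longest linear sequence: 7 (steps 1, 2, 3, 4, 6, 7, 8).

Steps most likely to fail

Step 2. Three processes could spoil it:
- chain growth of the vinyl ether at the ethoxycarbenium end before ring closure;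
- self-addition of enol ether regenerated from 5;
- beta-elimination of the phenol from the open-chain cation.

The fallback uses known chemistry and sets out from 1. Copper-catalysed O-alkylation of the para hydroxyl with 3-chloro-3-methylbut-1-yne (CuCl2 catalyst, DBU, MeCN, 0 °C) should give 1-[2,6-dihydroxy-4-(2-methylbut-3-yn-2-yloxy)phenyl]ethanone F1. Heating F1 in xylene at 140 °C should then trigger the aromatic propargyl Claisen rearrangement, 1,5-hydrogen shift and oxa-6π electrocyclisation. This comes back to the route at 7. It closes the pyran ring through C4–C4a and O1–C2 instead of inserting a two-carbon unit.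

Step 1. Three processes could spoil it:
- sequestration of copper by the o-hydroxyacetophenone chelate;
- oxidative coupling of the electron-rich triphenol;
- a second alkenylation at an ortho hydroxyl.

The fallback sets out from 1. Mitsunobu etherification of the most acidic, para hydroxyl with 1-chloropropan-2-ol (PPh3, DIAD, THF, 0 °C) should give racemic 1-[4-(1-chloropropan-2-yloxy)-2,6-dihydroxyphenyl]ethanone F2. Dehydrochlorination with KOtBu (3.5 equiv, THF, 0 to 23 °C) removes the hydrogen next to the ether oxygen. This comes back to the route at 3.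

Step 6. Zerovalent palladium could ionise the prenyl aryl ether and transfer the allyl group to the enolate. The silyl group could also migrate from O7 to the enolate oxygen.

The fallback sets out from 9 and postpones the prenyl group:
- The same alpha-arylation with commercial (4-bromophenoxy)(tert-butyl)dimethylsilane should give 2-{4-[(tert-butyldimethylsilyl)oxy]phenyl}-1-{5-methoxy-2,2-dimethyl-7-[(triisopropylsilyl)oxy]-2H-chromen-6-yl}ethanone F3.
- DABCO and air in DMF should give the corresponding ethane-1,2-dione F4.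
- TBAF and AcOH (2.2 equiv each) should give 1-(7-hydroxy-5-methoxy-2,2-dimethyl-2H-chromen-6-yl)-2-(4-hydroxyphenyl)ethane-1,2-dione F5.
- Alkylation with 11 (1.0 equiv, K2CO3, acetone, 23 °C) should take only the non-chelated hydroxyl of ring B.

This comes back to the route at 15.

Further compounds
F1 | step 2 | 1-[2,6-dihydroxy-4-(2-methylbut-3-yn-2-yloxy)phenyl]ethanone | CC(=O)c1c(O)cc(OC(C)(C)C#C)cc1O
F2 | step 1 | 1-[4-(1-chloropropan-2-yloxy)-2,6-dihydroxyphenyl]ethanone (racemic) | CC(=O)c1c(O)cc(OC(C)CCl)cc1O
F3 | step 6 | 2-{4-[(tert-butyldimethylsilyl)oxy]phenyl}-1-{5-methoxy-2,2-dimethyl-7-[(triisopropylsilyl)oxy]-2H-chromen-6-yl}ethanone | COc1c2C=CC(C)(C)Oc2cc(O[Si](C(C)C)(C(C)C)C(C)C)c1C(=O)Cc1ccc(O[Si](C)(C)C(C)(C)C)cc1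
F4 | step 6 | 1-{4-[(tert-butyldimethylsilyl)oxy]phenyl}-2-{5-methoxy-2,2-dimethyl-7-[(triisopropylsilyl)oxy]-2H-chromen-6-yl}ethane-1,2-dione | COc1c2C=CC(C)(C)Oc2cc(O[Si](C(C)C)(C(C)C)C(C)C)c1C(=O)C(=O)c1ccc(O[Si](C)(C)C(C)(C)C)cc1
F5 | step 6 | 1-(7-hydroxy-5-methoxy-2,2-dimethyl-2H-chromen-6-yl)-2-(4-hydroxyphenyl)ethane-1,2-dione | COc1c2C=CC(C)(C)Oc2cc(O)c1C(=O)C(=O)c1ccc(O)cc1
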